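**Structural features**

The target is a flavonol: a 4H-chromen-4-one in which ring A is fused to the pyranone ring C through C4a–C8a, with a 4-hydroxyphenyl ring B on C2 and a hydroxyl on C3. Ring A is oxygenated everywhere except C8: O1 on C8a, free hydroxyls on C5 and C6, and a hydrogen sulfate monoester on O7. There is no stereocentre in the target; the centres that appear on the way (C2, C3, C4) are all erased when ring C reaches the pyranone level. The fragile groups are the aryl sulfate, which does not tolerate acid or Lewis acids, and the 5,6-dihydroxy and 3-hydroxy-enone units, which oxidise easily once free. The real difficulty is regiochemistry and timing: four contiguous oxygens must be placed on ring A, O7 alone must be sulfated among five oxygens, and the sulfate must survive a neutral final deprotection. The key step uses the para relationship of O1 (on C8a) and O6 (on C6): ring A is the reduced form of a 2,6-dialkoxy-1,4-benzoquinone whose carbonyl next to the C4 side chain becomes O1, while the other carbonyl becomes the 6-hydroxyl. The hydrogen bond from the 5-hydroxyl to the C4 carbonyl supplies a built-in difference between O5 and O7, which is used at the sulfation stage.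

**Logic of the disconnections**

20 to 19: the three benzyl C–O bonds at O3, O6 and O4′ are cut last. A sulfate monoester tolerates neutral hydrogenolysis but not acidic or Lewis acidic dealkylation. The forward step must leave S–O7 and the C2=C3 bond of the pyranone untouched.

19 to 18: the S–O7 bond is cut. In 18 only O5 and O7 are free, and O5 is chelated to the C4 carbonyl, so O5 and O7 never need different protecting groups. The forward step must be a mono-sulfation that respects this difference.

18 to 17 to 16: the two allyl C–O bonds at O5 and O7 are cut, then the benzyl C–O bond at O3. Allyl is removable by zerovalent palladium without touching benzyl, and O3 must be capped so that it cannot compete for the sulfating agent. The forward steps are routine.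

16 to 14 to 12: the C3–O and C4–O bonds are removed, going back through 15, 14 and 13 to the C3=C4 alkene of 12. This lowers ring C to the 2H-chromene that an electrocyclisation can make. The forward demand is an oxidant that picks the electron-rich C3=C4 bond over two allyl ethers, and then a four-electron oxidation of the diol without C3–C4 cleavage.

12 to 11: the benzyl C–O bond at O6 is cut. The phenol freed by the key step is a para-alkoxyphenol and must be capped before any oxidant is used. This is also the point where O6 becomes distinct from O5 and O7.

11 to 8 (through 10 and 9): the O1–C2 bond is cut. Ring C opens to a cinnamyl chain on a hydroquinone and the only stereocentre disappears. The forward step must oxidise 8, tautomerise 9 in one sense only, and close 10 before the allyloxyquinone can rearrange or the product is oxidised further.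

8 to 4 + 7: the C4a–C4 bond is cut. The two open ring positions of 4 are equivalent by symmetry, so regiochemistry on ring A is not an issue, and the molecule falls into ring A and ring B halves. The forward step must stop at mono-alkylation, give the linear E chain, and avoid acid-induced ring closure.

7 to 5 + 6: the C2–C3 bond is cut. 7 ionises to the same allyl cation that its linear isomer would give, so a two-step olefination and reduction is replaced by one addition. The carbinol stereocentre is irrelevant.

4 to 3 to 1 + 2: the oxidation level is adjusted and the C5–O and C7–O bonds (flavone numbering) are cut. These carbons are vinylogous ester carbons in 1 and 3 and exchange their alkoxy groups, so two molecules of 2 are taken up for each molecule of 1. The forward exchange must go to completion at both sites without heating the allyloxyquinone.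

**Other disconnections considered**

Alternative 1: The cut is at C4a–C4 and C4–C3, with C4 supplied as carbon monoxide. In the forward step the aryl iodide A2, CO (1 atm) and the MgCl2/Et3N-derived enolate of ketone A3 would combine under Pd(dba)2 and Xantphos to give the open-chain diketone A1. Ring C would be closed afterwards by desilylation and cyclodehydration.
- In favour: the union is convergent, C4 arrives at the carbonyl level, and O3 arrives already benzylated. No oxidation of ring C is needed, which is better than the chosen plan, where C3 and C4 are raised by four electrons after ring closure. There are no alkene-bearing protecting groups, so the chemoselectivity question of step 7 does not arise; this is also better.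
- Against: A2 is a penta-substituted, very electron-rich iodide with oxygen substituents on both ortho positions. Oxidative addition to zerovalent palladium should be slow and the aroyl complex of divalent palladium hindered, so CO-free arylation and loss of iodine are likely competitors. A1 is more acidic than A3 and open to retro-Claisen fragmentation under the basic conditions. A2 needs three different protecting groups placed in a defined pattern plus a site-selective iodination, whereas the chosen plan takes the same oxygen pattern from the symmetry of 1.
- Comparison: on structure the two are equal, since both carry O5/O7 as one removable pair and O6 as a benzyl ether. On mechanism this is a metal-catalysed carbonylation with toxic gas against a metal-free pericyclic closure. On step economy the alternative is shorter after its key step, but the preparation of A2 should use up that gain. The sulfation and hydrogenolysis endgame is the same.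

Alternative 2: The cut is at C4–C4a. tert-Butyl hydroperoxide with catalytic Bu4NBr at about 100 °C would turn the formyl C–H of the Z enal A5 into an acyl radical that attacks an ortho carbon of the aryloxy ring and gives the flavone A4.
- In favour: the aryloxy ring of A5 is symmetric, so regiochemistry is settled by symmetry exactly as in the chosen plan (equal). Ring C is closed directly at the pyranone level with no metal, and no hydroquinone or quinone has to be handled (better).
- Against: A4 has no oxygen on C3, so a separate C3 hydroxylation is still required and the redox advantage is largely lost. Oxygen-centred radicals at 100 °C abstract benzylic and acetal hydrogens, and A5 has three benzyl ethers and two methoxymethyl groups. The nucleophilic acyl radical must attack an electron-rich carbon flanked by a methoxymethoxy group. Only the Z isomer of A5 can close.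
- Comparison: step economy is about equal once the C3 oxidation is counted. The chosen key step treats its protecting groups more gently. The alternative creates no transient stereocentre, but that is of no consequence since the one in the chosen plan is erased.

Alternative 3: The cut is at C3–C4. A triazolium-derived carbene (generated with DBU) would convert the ring A formyl group of dialdehyde A7 into an acyl anion equivalent that adds to the aliphatic formyl group, giving A6.
- In favour: C3–OH and C4=O are formed in one event, leaving ring C only two electrons short of the flavonol. On ring C redox economy this is better than the chosen plan. The conditions are mild and metal-free.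
- Against: the carbene must add first to the aromatic aldehyde, which is di-ortho-substituted and electron-rich and so the poorer electrophile. Addition to the aliphatic aldehyde would give a Breslow intermediate with an α-aryloxy leaving group, opening an internal redox path that expels the ring A phenoxide. The α-aryl-α-aryloxy aldehyde of A7 is highly enolisable and awkward to prepare and store. A6 still needs dehydrogenation under conditions where 3-hydroxychromanones can ring-contract.
- Comparison: both routes create stereocentres that are later erased (equal) and share the same endgame (equal). The chosen plan has the more predictable key step and the simpler front end, since the ring A half of A7 needs a regiodefined, fully differentiated tetraoxygenated benzene.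

Key step: step 5

Assumption: sulfate esters 19 and 20 are written as neutral hydrogen sulfates; in practice 19 would be carried as its sodium salt and the proton restored on an acidic resin at the very end, which does not change the equations.

Remark on structures: 8 and 11 map atom by atom onto flavone numbering (C1–OH of 8 becomes O1, C4–OH becomes the 6-hydroxyl, the C3 and C5 oxygens become O5 and O7), so the precursor and the chromene carry exactly the oxygen pattern the target requires.

Step 1
Reactants: 1 2,6-dimethoxy-1,4-benzoquinone; 2 prop-2-en-1-ol (two equivalents are incorporated; also the solvent)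
Product: 3 2,6-bis(prop-2-en-1-yloxy)cyclohexa-2,5-diene-1,4-dione
Conditions: 2 (solvent, large excess), TsOH·H2O (10 mol %), 40 °C, 200 mbar (MeOH distilled off), dark
Reagents that add atoms: prop-2-en-1-ol (the second equivalent, taken from the solvent), C=CCO
Why: Acid-catalysed vinylogous transesterification (addition–elimination at each of the two alkoxy-bearing quinone carbons), so two molecules of 2 are built in and two of methanol are released. The excess of 2 and removal of methanol drive both exchanges, and the low temperature keeps the allyloxyquinone from Claisen rearrangement.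

Step 2
Reactants: 3 2,6-bis(prop-2-en-1-yloxy)cyclohexa-2,5-diene-1,4-dione
Product: 4 2,6-bis(prop-2-en-1-yloxy)benzene-1,4-diol
Conditions: Na2S2O4, EtOAc/H2O, rt, Ar
Reagents that add atoms: none
Why: Dithionite reduction of a quinone to its hydroquinone; allyl ethers are inert and the product is kept under argon.

Step 3
Reactants: 5 4-(benzyloxy)benzaldehyde; 6 ethenylmagnesium bromide (CH2=CHMgBr)
Product: 7 1-[4-(benzyloxy)phenyl]prop-2-en-1-ol (racemic)
Conditions: CH2=CHMgBr (1.2 equiv), THF, 0 °C; aq NH4Cl
Reagents that add atoms: none
Why: Grignard 1,2-addition to an aromatic aldehyde; the carbinol centre is racemic and is lost on ionisation in step 4.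

Step 4
Reactants: 4 2,6-bis(prop-2-en-1-yloxy)benzene-1,4-diol; 7 1-[4-(benzyloxy)phenyl]prop-2-en-1-ol
Product: 8 2-{(2E)-3-[4-(benzyloxy)phenyl]prop-2-en-1-yl}-3,5-bis(prop-2-en-1-yloxy)benzene-1,4-diol
Conditions: 4 (2 equiv), TsOH·H2O (5 mol %), MeCN, 0 °C to rt, Ar
Reagents that add atoms: none
Why: Friedel–Crafts allylation: 7 ionises to an allyl cation stabilised by the para-benzyloxy group, and the only open (and equivalent) ring carbons of 4 attack its CH2 terminus so that styrene conjugation is kept and the E alkene results; excess 4 suppresses a second alkylation and the mild acid avoids ring closure onto the styrene.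

Step 5
Reactants: 8 2-{(2E)-3-[4-(benzyloxy)phenyl]prop-2-en-1-yl}-3,5-bis(prop-2-en-1-yloxy)benzene-1,4-diol
Product: 11 2-[4-(benzyloxy)phenyl]-5,7-bis(prop-2-en-1-yloxy)-2H-chromen-6-ol (racemic), via cinnamylquinone 9 (not isolated), via ortho-quinone methide 10 (not isolated)
Conditions: Ag2O (1.5 equiv), MgSO4, CH2Cl2, rt, dark; filter; then pyridine, 40 °C, Ar
Reagents that add atoms: none
Why: Monovalent silver oxide removes two electrons from 8 to give quinone 9, and the silver is filtered off so that the phenol formed later is not oxidised. In pyridine a C4 methylene hydrogen, allylic to the styrene and vinylogously alpha to the C6 carbonyl through C4a=C5, is moved to O6, giving the vinyl ortho-quinone methide 10 (O1=C8a–C4a=C4–C3=C2). 10 then closes by a thermal disrotatory oxa-6π electrocyclisation that forms O1–C2 and restores the aromaticity of ring A. The closest known reaction type is the base-induced isomerisation of 2-allyl- and 2-cinnamyl-1,4-benzoquinones to 6-hydroxy-2H-chromenes. Ring C is therefore closed in a pericyclic mode (formally 6-endo, oxygen onto the styryl terminus), not by ionic addition. C2 is formed with no controlling element and is racemic, which is harmless because C2 becomes sp2 in step 8. Regiochemistry is secured because only the C8a carbonyl is ortho to the side chain, and reversible tautomerisation funnels material through the Z exocyclic isomer that can close. The quinone stage is the only point where an allyloxy group could shift to C8, so the temperature is kept low.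

Step 6
Reactants: 11 2-[4-(benzyloxy)phenyl]-5,7-bis(prop-2-en-1-yloxy)-2H-chromen-6-ol
Product: 12 6-(benzyloxy)-2-[4-(benzyloxy)phenyl]-5,7-bis(prop-2-en-1-yloxy)-2H-chromene (racemic)
Conditions: BnBr, K2CO3, DMF, rt, Ar
Reagents that add atoms: benzyl bromide, BrCc1ccccc1
Why: Williamson ether synthesis on the only free phenol; capping O6 removes the oxidisable para-alkoxyphenol before step 7.

Step 7
Reactants: 12 6-(benzyloxy)-2-[4-(benzyloxy)phenyl]-5,7-bis(prop-2-en-1-yloxy)-2H-chromene
Product: 14 6-(benzyloxy)-2-[4-(benzyloxy)phenyl]-5,7-bis(prop-2-en-1-yloxy)-3,4-dihydro-2H-chromene-3,4-diol (racemic; diastereomer mixture), via 3,4-epoxide 13 (not isolated)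
Conditions: dimethyldioxirane (1.05 equiv, acetone), CH2Cl2, −40 °C; then THF/H2O, 0 °C to rt
Reagents that add atoms: dimethyldioxirane, CC1(C)OO1; water, O
Why: Dioxirane epoxidation followed by SN1 hydrolysis: the C3=C4 bond, conjugated with the trioxygenated ring A, is far more nucleophilic than the terminal allyl ether alkenes, and 13 opens at the cation-stabilised C4 with water; epoxidation should occur anti to the C2 aryl group and water may attack either face, but all three centres are erased in step 8.

Step 8
Reactants: 14 6-(benzyloxy)-2-[4-(benzyloxy)phenyl]-5,7-bis(prop-2-en-1-yloxy)-3,4-dihydro-2H-chromene-3,4-diol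
Product: 16 6-(benzyloxy)-2-[4-(benzyloxy)phenyl]-3-hydroxy-5,7-bis(prop-2-en-1-yloxy)-4H-chromen-4-one, via flavan-3,4-dione 15 (not isolated)
Conditions: IBX (2.5 equiv), DMSO, rt
Reagents that add atoms: none
Why: IBX oxidation of a 1,2-diol to the 1,2-dione without glycol cleavage, then keto–enol tautomerisation: the C2 hydrogen of 15 moves to O3, giving the aromatic pyranone; IBX forms no leaving group at the ionisable C4 position, unlike activated-DMSO methods.

Step 9
Reactants: 16 6-(benzyloxy)-2-[4-(benzyloxy)phenyl]-3-hydroxy-5,7-bis(prop-2-en-1-yloxy)-4H-chromen-4-one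
Product: 17 3,6-bis(benzyloxy)-2-[4-(benzyloxy)phenyl]-5,7-bis(prop-2-en-1-yloxy)-4H-chromen-4-one
Conditions: BnBr, K2CO3, DMF, 40 °C
Reagents that add atoms: benzyl bromide, BrCc1ccccc1
Why: Williamson ether synthesis on the acidic flavonol 3-hydroxyl, the only free OH, so that it cannot compete in the sulfation.

Step 10
Reactants: 17 3,6-bis(benzyloxy)-2-[4-(benzyloxy)phenyl]-5,7-bis(prop-2-en-1-yloxy)-4H-chromen-4-one
Product: 18 3,6-bis(benzyloxy)-2-[4-(benzyloxy)phenyl]-5,7-dihydroxy-4H-chromen-4-one
Conditions: Pd(PPh3)4 (5 mol %), morpholine (6 equiv), THF, rt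
Reagents that add atoms: none
Why: Tsuji–Trost-type deallylation: zerovalent palladium ionises both aryl allyl ethers to π-allyl complexes of divalent palladium, which morpholine intercepts; benzyl ethers are untouched.

Step 11
Reactants: 18 3,6-bis(benzyloxy)-2-[4-(benzyloxy)phenyl]-5,7-dihydroxy-4H-chromen-4-one
Product: 19 3,6-bis(benzyloxy)-2-[4-(benzyloxy)phenyl]-5-hydroxy-4-oxo-4H-chromen-7-yl hydrogen sulfate
Conditions: SO3·pyridine (2 equiv), pyridine, rt; aq NaHCO3 work-up (sodium salt)
Reagents that add atoms: sulfur trioxide–pyridine complex, O=S(=O)([O-])[n+]1ccccc1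
Why: O-sulfonation with an SO3–amine complex; the 7-hydroxyl is the most acidic and accessible phenol, while the 5-hydroxyl is held in a hydrogen bond to the C4 carbonyl and should not react under these mild conditions; the pyridinium counter-ion is exchanged for sodium so that it does not inhibit the next step.

Step 12
Reactants: 19 3,6-bis(benzyloxy)-2-[4-(benzyloxy)phenyl]-5-hydroxy-4-oxo-4H-chromen-7-yl hydrogen sulfate
Product: 20 3,5,6-trihydroxy-2-(4-hydroxyphenyl)-4-oxo-4H-chromen-7-yl hydrogen sulfate (CNP0164757.0)
Conditions: H2 (1 atm), Pd/C (10 %), MeOH/THF, rt; then sulfonic acid resin (H+ form), 0 °C, freeze-dry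
Reagents that add atoms: none
Why: Hydrogenolysis of three benzyl ethers under neutral conditions, which aryl sulfate salts and the pyranone C2=C3 bond should tolerate; brief cold contact with the acidic resin restores the proton without hydrolysing the sulfate.

**Compound list**

1 | 2,6-dimethoxy-1,4-benzoquinone | COC1=CC(=O)C=C(OC)C1=O | starting material
2 | prop-2-en-1-ol | C=CCO | starting material
3 | 2,6-bis(prop-2-en-1-yloxy)cyclohexa-2,5-diene-1,4-dione | C=CCOC1=CC(=O)C=C(OCC=C)C1=O | intermediate
4 | 2,6-bis(prop-2-en-1-yloxy)benzene-1,4-diol | C=CCOc1cc(O)cc(OCC=C)c1O | intermediate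
5 | 4-(benzyloxy)benzaldehyde | O=Cc1ccc(OCc2ccccc2)cc1 | starting material
6 | ethenylmagnesium bromide | C=C[Mg]Br | starting material
7 | 1-[4-(benzyloxy)phenyl]prop-2-en-1-ol (racemic) | C=CC(O)c1ccc(OCc2ccccc2)cc1 | intermediate
8 | 2-{(2E)-3-[4-(benzyloxy)phenyl]prop-2-en-1-yl}-3,5-bis(prop-2-en-1-yloxy)benzene-1,4-diol | Oc1cc(OCC=C)c(O)c(OCC=C)c1C/C=C/c1ccc(OCc2ccccc2)cc1 | intermediate
9 | 2-{(2E)-3-[4-(benzyloxy)phenyl]prop-2-en-1-yl}-3,5-bis(prop-2-en-1-yloxy)cyclohexa-2,5-diene-1,4-dione | O=C1C=C(OCC=C)C(=O)C(OCC=C)=C1C/C=C/c1ccc(OCc2ccccc2)cc1 | intermediate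
10 | (6Z)-6-{(2E)-3-[4-(benzyloxy)phenyl]prop-2-en-1-ylidene}-4-hydroxy-3,5-bis(prop-2-en-1-yloxy)cyclohexa-2,4-dien-1-one | O=C1C=C(OCC=C)C(O)=C(OCC=C)/C1=C/C=C/c1ccc(OCc2ccccc2)cc1 | intermediate
11 | 2-[4-(benzyloxy)phenyl]-5,7-bis(prop-2-en-1-yloxy)-2H-chromen-6-ol (racemic) | C=CCOc1cc2OC(c3ccc(OCc4ccccc4)cc3)C=Cc2c(OCC=C)c1O | intermediate
12 | 6-(benzyloxy)-2-[4-(benzyloxy)phenyl]-5,7-bis(prop-2-en-1-yloxy)-2H-chromene (racemic) | C=CCOc1cc2OC(c3ccc(OCc4ccccc4)cc3)C=Cc2c(OCC=C)c1OCc1ccccc1 | intermediate
13 | 6-(benzyloxy)-2-[4-(benzyloxy)phenyl]-3,4-epoxy-5,7-bis(prop-2-en-1-yloxy)-3,4-dihydro-2H-chromene (racemic) | C=CCOc1cc2OC(c3ccc(OCc4ccccc4)cc3)C3OC3c2c(OCC=C)c1OCc1ccccc1 | intermediate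
14 | 6-(benzyloxy)-2-[4-(benzyloxy)phenyl]-5,7-bis(prop-2-en-1-yloxy)-3,4-dihydro-2H-chromene-3,4-diol (racemic; diastereomer mixture) | C=CCOc1cc2OC(c3ccc(OCc4ccccc4)cc3)C(O)C(O)c2c(OCC=C)c1OCc1ccccc1 | intermediate
15 | 6-(benzyloxy)-2-[4-(benzyloxy)phenyl]-5,7-bis(prop-2-en-1-yloxy)-2H-chromene-3,4-dione (racemic) | C=CCOc1cc2OC(c3ccc(OCc4ccccc4)cc3)C(=O)C(=O)c2c(OCC=C)c1OCc1ccccc1 | intermediate
16 | 6-(benzyloxy)-2-[4-(benzyloxy)phenyl]-3-hydroxy-5,7-bis(prop-2-en-1-yloxy)-4H-chromen-4-one | O=c1c(O)c(-c2ccc(OCc3ccccc3)cc2)oc2cc(OCC=C)c(OCc3ccccc3)c(OCC=C)c12 | intermediate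
17 | 3,6-bis(benzyloxy)-2-[4-(benzyloxy)phenyl]-5,7-bis(prop-2-en-1-yloxy)-4H-chromen-4-one | O=c1c(OCc2ccccc2)c(-c2ccc(OCc3ccccc3)cc2)oc2cc(OCC=C)c(OCc3ccccc3)c(OCC=C)c12 | intermediate
18 | 3,6-bis(benzyloxy)-2-[4-(benzyloxy)phenyl]-5,7-dihydroxy-4H-chromen-4-one | O=c1c(OCc2ccccc2)c(-c2ccc(OCc3ccccc3)cc2)oc2cc(O)c(OCc3ccccc3)c(O)c12 | intermediate
19 | 3,6-bis(benzyloxy)-2-[4-(benzyloxy)phenyl]-5-hydroxy-4-oxo-4H-chromen-7-yl hydrogen sulfate | O=c1c(OCc2ccccc2)c(-c2ccc(OCc3ccccc3)cc2)oc2cc(OS(=O)(=O)O)c(OCc3ccccc3)c(O)c12 | intermediate
20 | 3,5,6-trihydroxy-2-(4-hydroxyphenyl)-4-oxo-4H-chromen-7-yl hydrogen sulfate | O=c1c(O)c(-c2ccc(O)cc2)oc2cc(OS(=O)(=O)O)c(O)c(O)c12 | target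

**Step count and least certain steps**

Total: 12 steps. Longest linear sequence: 11 steps (steps 1, 2 and 4 to 12); step 3 is a one-step side branch.

Step 5 (key step). The most likely failures are a sigmatropic shift of the C7 allyloxy group to C8 at the quinone stage, addition of pyridine to the unsubstituted C8 position of 9, or further oxidation of the product phenol by residual silver or air. The fallback generates the same ortho-quinone methide without an oxidant. It sets out from 4 and 5. Wittig olefination of 5 with (triphenylphosphoranylidene)acetaldehyde in toluene at 80 °C should give (2E)-3-[4-(benzyloxy)phenyl]prop-2-enal F1. Condensation of 4 with F1 under catalytic ethylenediammonium diacetate in toluene at reflux under argon (a known chromene annulation of electron-rich phenols with enals) should pass through 10 and return to the route at 11.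

Step 1. The second methoxy exchange may stall, or the allyloxyquinone may undergo an O-to-C allyl shift if heat is applied to remove methanol. The fallback never heats an allyloxyquinone. It sets out from 2 and commercial benzene-1,3,5-triol F2. Acid-catalysed etherification of F2 in 2 (dry HCl, 60 °C) should give 3,5-bis(prop-2-en-1-yloxy)phenol F3. Para-oxidation of F3 with potassium nitrosodisulfonate, (KSO3)2NO, in aqueous KH2PO4/acetone at rt should give the quinone and return to the route at 3.

Step 4. A second alkylation at the remaining ring position, attack through the benzylic end of the cation, or acid-induced addition of the new ortho hydroxyl across the styrene may erode the yield. The fallback avoids acid. It sets out from 4 and 7. Treatment of 7 with PBr3 in Et2O at 0 °C, with allylic transposition, should give 1-(benzyloxy)-4-[(1E)-3-bromoprop-1-en-1-yl]benzene F4. F4 is used at once to alkylate the monosodium phenoxide of 4 (NaH, toluene, 0 °C to rt) at the ortho carbon, the classical C-alkylation of phenoxides in non-polar media, returning to the route at 8.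

Step 8. Oxidative cleavage of the C3–C4 bond, ionisation of the C4 hydroxyl before it is oxidised, or further oxidation of the flavonol enol may occur. The fallback separates the two oxidations and sets out from 14. MnO2 in CH2Cl2 at rt should oxidise only the benzylic C4 hydroxyl, giving 6-(benzyloxy)-2-[4-(benzyloxy)phenyl]-3-hydroxy-5,7-bis(prop-2-en-1-yloxy)-2,3-dihydro-4H-chromen-4-one F5. Cu(OAc)2 in pyridine/MeOH at 60 °C (ketol to diketone oxidation by divalent copper) should then give 15, which tautomerises and returns to the route at 16.

Step 11. Sulfation may also reach the chelated 5-hydroxyl, or the sulfate may be lost during purification of a polar salt. The fallback uses a neutral, chromatographable sulfate diester and sets out from 18. 2,2,2-Trichloroethyl chlorosulfate with Et3N and catalytic DMAP in THF at 0 °C should give 3,6-bis(benzyloxy)-2-[4-(benzyloxy)phenyl]-5-hydroxy-4-oxo-4H-chromen-7-yl 2,2,2-trichloroethyl sulfate F6. Pd/C with HCO2NH4 in MeOH at rt should remove the trichloroethyl group and the three benzyl groups together, returning to the route at 20 after the same acidic resin treatment.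

**Further compounds**

F1 | step 5 | (2E)-3-[4-(benzyloxy)phenyl]prop-2-enal | O=C/C=C/c1ccc(OCc2ccccc2)cc1
F2 | step 1 | benzene-1,3,5-triol | Oc1cc(O)cc(O)c1
F3 | step 1 | 3,5-bis(prop-2-en-1-yloxy)phenol | C=CCOc1cc(O)cc(OCC=C)c1
F4 | step 4 | 1-(benzyloxy)-4-[(1E)-3-bromoprop-1-en-1-yl]benzene | BrC/C=C/c1ccc(OCc2ccccc2)cc1
F5 | step 8 | 6-(benzyloxy)-2-[4-(benzyloxy)phenyl]-3-hydroxy-5,7-bis(prop-2-en-1-yloxy)-2,3-dihydro-4H-chromen-4-one (racemic) | C=CCOc1cc2OC(c3ccc(OCc4ccccc4)cc3)C(O)C(=O)c2c(OCC=C)c1OCc1ccccc1
F6 | step 11 | 3,6-bis(benzyloxy)-2-[4-(benzyloxy)phenyl]-5-hydroxy-4-oxo-4H-chromen-7-yl 2,2,2-trichloroethyl sulfate | O=c1c(OCc2ccccc2)c(-c2ccc(OCc3ccccc3)cc2)oc2cc(OS(=O)(=O)OCC(Cl)(Cl)Cl)c(OCc3ccccc3)c(O)c12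
A1 | alternative 1 | 2-(benzyloxy)-1-{3-(benzyloxy)-6-[(tert-butyldimethylsilyl)oxy]-2,4-bis(methoxymethoxy)phenyl}-3-[4-(benzyloxy)phenyl]propane-1,3-dione | CC(C)(C)[Si](C)(C)Oc1cc(OCOC)c(OCc2ccccc2)c(OCOC)c1C(=O)C(OCc1ccccc1)C(=O)c1ccc(OCc2ccccc2)cc1
A2 | alternative 1 | [4-(benzyloxy)-2-iodo-3,5-bis(methoxymethoxy)phenoxy](tert-butyl)dimethylsilane | CC(C)(C)[Si](C)(C)Oc1cc(OCOC)c(OCc2ccccc2)c(OCOC)c1I
A3 | alternative 1 | 2-(benzyloxy)-1-[4-(benzyloxy)phenyl]ethan-1-one | O=C(COCc1ccccc1)c1ccc(OCc2ccccc2)cc1
A4 | alternative 2 | 6-(benzyloxy)-2-[4-(benzyloxy)phenyl]-5,7-bis(methoxymethoxy)-4H-chromen-4-one | O=c1cc(-c2ccc(OCc3ccccc3)cc2)oc2cc(OCOC)c(OCc3ccccc3)c(OCOC)c12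
A5 | alternative 2 | (2Z)-3-[4-(benzyloxy)-3,5-bis(methoxymethoxy)phenoxy]-3-[4-(benzyloxy)phenyl]prop-2-enal | O=C/C=C(\Oc1cc(OCOC)c(OCc2ccccc2)c(OCOC)c1)c1ccc(OCc2ccccc2)cc1
A6 | alternative 3 | 6-(benzyloxy)-2-[4-(benzyloxy)phenyl]-3-hydroxy-5,7-bis(methoxymethoxy)-2,3-dihydro-4H-chromen-4-one (racemic, mixture of diastereomers) | O=C1C(O)C(c2ccc(OCc3ccccc3)cc2)Oc2cc(OCOC)c(OCc3ccccc3)c(OCOC)c12
A7 | alternative 3 | 3-(benzyloxy)-6-{1-[4-(benzyloxy)phenyl]-2-oxoethoxy}-2,4-bis(methoxymethoxy)benzaldehyde (racemic) | O=CC(Oc1cc(OCOC)c(OCc2ccccc2)c(OCOC)c1C=O)c1ccc(OCc2ccccc2)cc1
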